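**Strategy.** The target is a trans-3,4-dibenzyl-γ-butyrolactone (ring atoms O1, C2 carbonyl, C3, C4, C5). The benzylic CH2 on C4 stands 1,3 to C3, so tying that CH2 back to C3 gives a lactone-fused cyclopropane, ethyl (1S,5R)-2-oxo-3-oxabicyclo[3.1.0]hexane-1-carboxylate 6, whose C4 stereocentre is bought with (R)-epichlorohydrin. The key step runs this in reverse: a copper-catalysed aryl Grignard reagent opens the doubly carbonyl-activated cyclopropane of 6 at its CH2 (aryl–CH2 bond), and the released malonate-type enolate at C3 is benzylated in the same flask (C3–CH2 bond), with no ring formed. Ester removal under equilibrating conditions then leaves C3 trans to C4.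

Key step: step 3

Assumption: malonate opens (R)-epichlorohydrin at the epoxide CH2 before chloride is displaced, so the stereocentre is inverted once, in the cyclopropane closure; on that basis 1 leads to the (1S,5R)-lactone and to 4R in the target, and all descriptors below were derived accordingly.

**Step 1**
Reactants: 1 (R)-epichlorohydrin; 2 diethyl malonate
Product: 6 ethyl (1S,5R)-2-oxo-3-oxabicyclo[3.1.0]hexane-1-carboxylate, via chlorohydrin alkoxide 3 (not isolated), via epoxy malonate 4 (not isolated), via cyclopropyl carbinol 5 (not isolated)
Conditions: NaOEt (1.05 equiv), 2 (1.1 equiv), EtOH, 0 °C → reflux; AcOH quench; distillation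
Reagents that add atoms: none
Why: This is a base-mediated alkylation–cyclopropanation–lactonisation cascade in which sodiomalonate opens the epoxide of 1 at its CH2, alkoxide 3 expels chloride to give epoxide 4, the re-formed malonate anion closes the cyclopropane by 3-exo-tet attack with inversion at the former epichlorohydrin stereocentre (which becomes the 5R ring-fusion CH), and the alkoxide of 5 lactonises onto the cis ester, which fixes C1 as S because the fused bicycle can only be cis.

**Step 2**
Reactants: 7 5-bromo-1,2,3-trimethoxybenzene
Product: 8 3,4,5-trimethoxyphenylmagnesium bromide (titrated THF solution, used directly)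
Conditions: Mg turnings, I2 (cat.), THF, 45–60 °C
Reagents that add atoms: magnesium, [Mg]
Why: Grignard formation by oxidative insertion of magnesium into the aryl C–Br bond is routine for this electron-rich bromide once the metal is activated with iodine, and aryl methyl ethers are inert to it.

**Step 3**
Reactants: 6 ethyl (1S,5R)-2-oxo-3-oxabicyclo[3.1.0]hexane-1-carboxylate; 8 3,4,5-trimethoxyphenylmagnesium bromide; 9 3,4,5-trimethoxybenzyl bromide
Product: 11 ethyl (3R,4R)-2-oxo-3,4-bis(3,4,5-trimethoxybenzyl)tetrahydrofuran-3-carboxylate, via bromomagnesium enolate 10 (not isolated)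
Conditions: 8 (1.15 equiv), CuI (10 mol%), THF, −40 → −15 °C; then 9 (1.4 equiv), DMPU, Bu4NI (10 mol%), −15 → 40 °C; aq NH4Cl
Reagents that add atoms: none
Why: The Grignard reagent and catalytic CuI give a diarylcuprate Ar2CuMgBr (monovalent copper) that attacks C6, the cyclopropane CH2 of 6, from the side opposite the C1–C6 bond in an SN2-like homoconjugate addition (formally through a trivalent aryl-alkyl copper species and reductive elimination), so the aryl–CH2 bond forms while the C1–C6 electrons flow into the chelated bromomagnesium enolate 10. The closest known reaction type is the CuI-catalysed Grignard opening of cyclopropane-1,1-dicarbonyl compounds, this bicyclic lactone included, followed by the classical C-alkylation of a malonate-type enolate with a benzylic bromide, which DMPU and iodide catalysis should accelerate. No ring is closed, since the lactone is already in place and the cyclopropane is consumed. C4 of the product (C5 of 6) is not a reacting atom and keeps the R configuration derived from 1, whereas the new quaternary C3 is set under substrate control by approach of 9 anti to the freshly installed C4 benzyl group; step 4 erases that centre, so its level of control is not critical. The step needs attack at the CH2 carbon in preference to the ring-fusion CH and to 1,2-addition at the two carbonyls, which the lower substitution of the CH2, the soft cuprate at low temperature and the polarisation of the C1–C6 bond by two geminal carbonyls should secure. C- over O-benzylation is expected from the chelated enolate and the soft electrophile.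

**Step 4**
Reactants: 11 ethyl (3R,4R)-2-oxo-3,4-bis(3,4,5-trimethoxybenzyl)tetrahydrofuran-3-carboxylate
Product: 15 (−)-cubebininolide, (3R,4R)-3,4-bis(3,4,5-trimethoxybenzyl)dihydrofuran-2(3H)-one, via lithium carboxylate 12 (not isolated), via lithium enolate 13 (not isolated), via cis lactone 14 (not isolated)
Conditions: LiCl (3 equiv), H2O (2 equiv), DMSO, 155 °C; then DBU (0.5 equiv), 80 °C, same flask; 1 M HCl work-up
Reagents that add atoms: none
Why: In this Krapcho dealkoxycarbonylation chloride dealkylates the ethyl ester on the quaternary carbon by SN2, carboxylate 12 loses CO2 to enolate 13, and protonation followed by DBU-mediated enolisation should funnel any cis lactone 14 into the more stable trans lactone 15, so C3 is set thermodynamically as R relative to the untouched C4 while the aryl methyl ethers and the lactone survive.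

**Compound list**
1 | (R)-epichlorohydrin | ClC[C@H]1CO1 | starting material
2 | diethyl malonate | CCOC(=O)CC(=O)OCC | starting material
3 | diethyl 2-[(2R)-3-chloro-2-hydroxypropyl]propanedioate (present as its sodium alkoxide, not isolated) | ClC[C@H](O)CC(C(=O)OCC)C(=O)OCC | intermediate
4 | diethyl 2-{[(2R)-oxiran-2-yl]methyl}propanedioate (not isolated) | C1[C@H](O1)CC(C(=O)OCC)C(=O)OCC | intermediate
5 | diethyl (2R)-2-(hydroxymethyl)cyclopropane-1,1-dicarboxylate (present as its sodium alkoxide, not isolated) | OC[C@@H]1CC1(C(=O)OCC)C(=O)OCC | intermediate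
6 | ethyl (1S,5R)-2-oxo-3-oxabicyclo[3.1.0]hexane-1-carboxylate | C1[C@H]2COC(=O)[C@@]12C(=O)OCC | intermediate
7 | 5-bromo-1,2,3-trimethoxybenzene | COc1cc(Br)cc(OC)c1OC | starting material
8 | 3,4,5-trimethoxyphenylmagnesium bromide | COc1cc([Mg]Br)cc(OC)c1OC | intermediate
9 | 3,4,5-trimethoxybenzyl bromide | COc1cc(CBr)cc(OC)c1OC | starting material
10 | bromomagnesium enolate of ethyl (4R)-2-oxo-4-(3,4,5-trimethoxybenzyl)tetrahydrofuran-3-carboxylate (not isolated) | COc1cc(C[C@H]2COC(O[Mg]Br)=C2C(=O)OCC)cc(OC)c1OC | intermediate
11 | ethyl (3R,4R)-2-oxo-3,4-bis(3,4,5-trimethoxybenzyl)tetrahydrofuran-3-carboxylate | COc1cc(C[C@H]2COC(=O)[C@]2(C(=O)OCC)Cc2cc(OC)c(OC)c(OC)c2)cc(OC)c1OC | intermediate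
12 | lithium (3R,4R)-2-oxo-3,4-bis(3,4,5-trimethoxybenzyl)tetrahydrofuran-3-carboxylate (not isolated) | COc1cc(C[C@H]2COC(=O)[C@]2(C(=O)[O-])Cc2cc(OC)c(OC)c(OC)c2)cc(OC)c1OC.[Li+] | intermediate
13 | lithium enolate of (4R)-3,4-bis(3,4,5-trimethoxybenzyl)dihydrofuran-2(3H)-one (not isolated) | COc1cc(C[C@H]2COC(O[Li])=C2Cc2cc(OC)c(OC)c(OC)c2)cc(OC)c1OC | intermediate
14 | (3S,4R)-3,4-bis(3,4,5-trimethoxybenzyl)dihydrofuran-2(3H)-one, the cis C3 epimer (not isolated) | COc1cc(C[C@H]2COC(=O)[C@H]2Cc2cc(OC)c(OC)c(OC)c2)cc(OC)c1OC | intermediate
15 | (−)-cubebininolide, (3R,4R)-3,4-bis(3,4,5-trimethoxybenzyl)dihydrofuran-2(3H)-one | COc1cc(C[C@H]2COC(=O)[C@@H]2Cc2cc(OC)c(OC)c(OC)c2)cc(OC)c1OC | target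

**Step count:** 4 steps in total; longest linear sequence 3 steps (steps 1, 3, 4, or 2, 3, 4).

**Steps most likely to fail**

1. Step 3. The chelated magnesium enolate may alkylate sluggishly, so that it is merely protonated on work-up, while residual aryl Grignard reagent couples with the benzyl bromide; carbonyl addition by the Grignard reagent is a second possible diversion. The fallback decouples the two bond formations and sets out from 6 and 8. The CuI-catalysed ring opening is run alone and quenched with dilute HCl, and ethyl (3S,4R)-2-oxo-4-(3,4,5-trimethoxybenzyl)tetrahydrofuran-3-carboxylate F1 is isolated (trans epimer expected to predominate at the enolisable C3). F1 is then C-benzylated with 9 as its potassium enolate (K2CO3, acetone, reflux), a classical alkylation of an α-alkoxycarbonyl lactone, which returns to the route at 11.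

2. Step 4. Chloride may dealkylate the hindered quaternary ester slowly or attack the lactone CH2–O carbon instead, opening the ring. The fallback sets out from 11 and replaces nucleophilic dealkylation by hydrolysis: KOH in aqueous EtOH at reflux cleaves both the ester and the lactone, and acidification with HCl gives 2-[(2R)-1-hydroxy-3-(3,4,5-trimethoxyphenyl)propan-2-yl]-2-(3,4,5-trimethoxybenzyl)propanedioic acid F2. F2 relactonises on warming to (4R)-2-oxo-3,4-bis(3,4,5-trimethoxybenzyl)tetrahydrofuran-3-carboxylic acid F3 (C3 epimers). Heating F3 in toluene at 110 °C should expel CO2, and DBU in the same solvent equilibrates C3, which returns to the route at 15.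

3. Step 1. Enantiopurity may erode if direct displacement of chloride competes with epoxide opening, since the two pathways lead to opposite enantiomers of 6. The fallback sets out from 2 and purchased (R)-glycidol (OC[C@@H]1CO1) and enforces a single pathway with a far better leaving group. The alcohol is converted with Tf2O and 2,6-lutidine (CH2Cl2, −30 °C) into [(2S)-oxiran-2-yl]methyl trifluoromethanesulfonate F4. The sodium salt of 2 (NaH, THF, 0 °C → room temperature) displaces the triflate directly to give 4, which should pass through 5 as in step 1 and return to the route at 6.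

**Further compounds**
F1 | step 3 | ethyl (3S,4R)-2-oxo-4-(3,4,5-trimethoxybenzyl)tetrahydrofuran-3-carboxylate | COc1cc(C[C@H]2COC(=O)[C@@H]2C(=O)OCC)cc(OC)c1OC
F2 | step 4 | 2-[(2R)-1-hydroxy-3-(3,4,5-trimethoxyphenyl)propan-2-yl]-2-(3,4,5-trimethoxybenzyl)propanedioic acid | COc1cc(C[C@@H](CO)C(Cc2cc(OC)c(OC)c(OC)c2)(C(=O)O)C(=O)O)cc(OC)c1OC
F3 | step 4 | (4R)-2-oxo-3,4-bis(3,4,5-trimethoxybenzyl)tetrahydrofuran-3-carboxylic acid (C3 epimers) | COc1cc(C[C@H]2COC(=O)C2(C(=O)O)Cc2cc(OC)c(OC)c(OC)c2)cc(OC)c1OC
F4 | step 1 | [(2S)-oxiran-2-yl]methyl trifluoromethanesulfonate | FC(F)(F)S(=O)(=O)OC[C@@H]1CO1
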